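In a one-step world every substrate becomes target, whatever the charge; the red and blue runs show something else.

the same everywhere: gas phase 6.1 mM (held)
- red: substrate 0.034 M; run made earlier
- blue: substrate 0.075 M; run made earlier
- flask: substrate 0.050 M; time 10 d

| run | time / d | target / % |
|---|---|---|
| red | 1.04 | 33 |
| red | 2.08 | 50 |
| red | 3.00 | 57 |
| red | 4.00 | 61 |
| red | 5.00 | 62 |
| red | 6.00 | 67 |
| blue | 0.417 | 8 |
| blue | 1.25 | 22 |
| blue | 2.00 | 36 |
| blue | 3.00 | 35 |
| blue | 5.00 | 42 |
| blue | 6.00 | 43 |

(scatter of a reading: 2 percentage points)

* the target standing at 10 d, as a percentage of the substrate charged
* the change that raises the amount of target at 10 d, in percent of the substrate charged most ("none" if none brings more than 2 percentage points) (Thursday's / Saturday's / none)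
* amount of target at 10 d, in percent of the substrate charged, after Saturday's

- at the start none of the gas phase is in solution

- Thursday's: doubling the transfer coefficient of the gas phase, all else as stated
- Saturday's: doubling the saturation concentration of gas phase, all else as stated

1. First day. No gas is in solution at the start, and the readings give on average 10.8 mM d⁻¹ of target in red up to 1.04 d and 13.2 mM d⁻¹ in blue up to 1.25 d. The charge rises by a factor of 2.21 and the early rate by 1.22, less than the charge, so [dissolved gas] appears to hold the target step back.

2. Middle. At 3.00 d red stands at 57% and blue at 35%, and both curves are bending.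

3. End. The last two readings average 64.5% in red and 42.5% in blue, lower at the larger charge. This reckoning assumes an unseen route that goes with [substrate] squared, against a target route that goes with [substrate] at steady [dissolved gas]. The ratio of the two rates then grows with the charge.

4. Rule. Missing share over target share, per molar charged, is 16.2 M⁻¹ in red and 18.0 M⁻¹ in blue, with mean 17.1 M⁻¹. Call this the loss coefficient, a selectivity factor, read here from scattered readings with the gas phase held at 6.1 mM: missing share over target share per molar of substrate charged.

5. This flask. In this reckoning, with the gas phase held at 6.1 mM, the target share is one over one plus coefficient times charge. Taking the flask as flat by 10 d, 0.050 M gives 53.9%.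

6. Changes. This reckoning lets the coefficient fall as [dissolved gas] rises. Saturday's raises the ceiling of [dissolved gas], so the coefficient is taken as 8.55 M⁻¹, giving 70.0%. Thursday's speeds the filling but leaves the ceiling at 6.1 mM, so this reckoning picks Saturday's.

The forecast gives 56%, Saturday's and 81%, in its words “Saturday's wins”.

The flask gives 54.9%. The best change is Saturday's, gaining 13 percentage points against 5.2 points for Thursday's, and reaching 68.4%.

    gas phase ⇌ dissolved gas, rate k1*(csat - [dissolved gas]) (kL = 0.282 h⁻¹)
    substrate + dissolved gas → target (k = 6.61 M⁻¹ h⁻¹)
    2 substrate → homo dimer (k = 0.239 M⁻¹ h⁻¹)
    substrate + target → side product (k = 0.184 M⁻¹ h⁻¹)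
    dissolved gas → decomposed reagent (k = 0.0515 h⁻¹)

The result puts the loss coefficient of this flask at 16.4 M⁻¹, its missing share being side product and homo dimer together. In this flask at 1.00 d, with [dissolved gas] at 0.00357 M, substrate going to homo dimer over substrate going to target, per molar of substrate standing, is 20.3 M⁻¹. In the neighbouring flask with 0.030 M of substrate, the coefficient from red and blue gives 66.1%, and that flask stands at 68.1%.

The runs are simulated on assumed constants.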